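**Plan**

- Retrosynthesis: the six hydroxyls are traced back to six aryl acetates. The C5–vinyl bond on ring A is then cut to an aryl triflate and 3,5-diacetoxystyrene (ring E). Last, C3–C3a and O1–C2 are cut together, which gives the olefin of a ring D-diacetylated piceatannol (rings C and D) and 1,4-benzoquinone (ring A at the oxidised level; its two oxygens become O1 and the C5 oxygen).
- Enabling feature: on ring A, O1 (on C7a) and C5 are para, so ring A can enter as a quinone whose CH carbon becomes C3a. Ring C carries a hydroxyl para to C2, which makes the olefin carbon next to ring D (C3) nucleophilic and turns C2 into a quinone methide carbon onto which O1 can close.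
- Forward order: ring D acetylation of piceatannol; [3+2] annulation that builds the dihydrofuran ring (O1, C2, C3, C3a, C7a) onto ring A; triflation at C5 and acetylation of ring C; Heck attachment of the ring E styryl arm; global deacetylation.
- Stereochemistry: C3 comes from a chiral phosphoric acid in the C–C bond-forming event, and C2 from C3 in the ring closure (trans). The E olefin comes from the Heck reaction. No later step touches C2 or C3.

Key step: step 2

Assumption: the sense of induction of the binaphthyl phosphoric acid cannot be predicted for this substrate; both antipodes are equally available, and the one that leads to the (2S,3S) series is chosen by trial.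

**Route**

Step 1
Reactants: 1 piceatannol
Product: 4 3,5-di-O-acetylpiceatannol, via piceatannol catechol phenylboronate 2 (not isolated), via diacetyl piceatannol phenylboronate 3 (not isolated)
Conditions: PhB(OH)2, 4 Å MS, THF, rt; then Ac2O, pyridine, 0 °C → rt; then pinacol, THF/H2O, rt
Reagents that add atoms: acetic anhydride, CC(=O)OC(C)=O
Why: Phenylboronic acid condenses selectively with the ring C catechol to a five-membered cyclic boronate (transient diol protection), so that O-acetylation should esterify only the two ring D hydroxyls, and exchange of boron to pinacol then returns the free catechol.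

Step 2
Reactants: 4 3,5-di-O-acetylpiceatannol; 5 1,4-benzoquinone
Product: 7 5-[(2S,3S)-2-(3,4-dihydroxyphenyl)-5-hydroxy-2,3-dihydro-1-benzofuran-3-yl]-1,3-phenylene diacetate, via quinone methide hydroquinone 6 (not isolated)
Conditions: TRIP [3,3'-bis(2,4,6-triisopropylphenyl)-1,1'-binaphthyl-2,2'-diyl hydrogen phosphate] (10 mol %, the enantiomer that gives the (2S,3S) product), toluene/CH2Cl2, 4 Å MS, −20 → 0 °C, argon, slow addition of 5
Reagents that add atoms: none
Why: Proposed new method: the phosphoric acid is expected to hold the C4' hydroxyl of ring C on its P=O oxygen and a carbonyl of 5 on its P–OH, so that the olefin carbon next to ring D (future C3) adds to a quinone CH (future C3a) in a vinylogous Michael addition that leaves ring C as a para-quinone methide and, after enolisation, ring A as hydroquinone 6. The hydroquinone oxygen ortho to the new bond (future O1) then adds to the exocyclic methide carbon (future C2) in a 5-exo-trig oxa-1,6-addition, which closes the dihydrofuran ring and restores ring C as a catechol. The closest known reaction type is the chiral phosphoric acid catalysed formal [3+2] annulation of quinones and quinone monoimines with ortho-hydroxyaryl alkenes, vinylindoles and enecarbamates, together with the acid-promoted racemic [3+2] of quinones with para-oxygenated propenylbenzenes; what is new is a para-hydroxystilbene as the two-carbon partner. C3 is set in the C–C bond formation by the catalyst pocket, and C2 is set in the ring closure by C3, the oxygen adding anti to the ring D aryl group, with reversible closure through the methide also favouring trans. Only 5 is electrophilic and only 4 nucleophilic, so no homodimer can form; the para hydroxyl of ring C decides which olefin carbon attacks, and the two acetates keep ring D from reacting as an arene nucleophile.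

Step 3
Reactants: 7 5-[(2S,3S)-2-(3,4-dihydroxyphenyl)-5-hydroxy-2,3-dihydro-1-benzofuran-3-yl]-1,3-phenylene diacetate
Product: 10 (2S,3S)-3-(3,5-diacetoxyphenyl)-2-(3,4-dihydroxyphenyl)-2,3-dihydro-1-benzofuran-5-yl trifluoromethanesulfonate, via triol catechol phenylboronate 8 (not isolated), via triflate phenylboronate 9 (not isolated)
Conditions: PhB(OH)2, 4 Å MS, THF, rt; then PhNTf2, Et3N, CH2Cl2, 0 °C → rt; then pinacol, THF/H2O, rt
Reagents that add atoms: N-phenyl-bis(trifluoromethanesulfonimide), O=S(=O)(N(c1ccccc1)S(=O)(=O)C(F)(F)F)C(F)(F)F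
Why: The same transient boronate masking of the ring C catechol leaves the C5 hydroxyl as the only free phenol for O-triflation (sulfonylation) with N-phenyltriflimide, after which pinacol exchange frees the catechol, and neither stereocentre is touched.

Step 4
Reactants: 10 (2S,3S)-3-(3,5-diacetoxyphenyl)-2-(3,4-dihydroxyphenyl)-2,3-dihydro-1-benzofuran-5-yl trifluoromethanesulfonate
Product: 11 (2S,3S)-2-(3,4-diacetoxyphenyl)-3-(3,5-diacetoxyphenyl)-2,3-dihydro-1-benzofuran-5-yl trifluoromethanesulfonate
Conditions: Ac2O, pyridine, DMAP (cat.), CH2Cl2, 0 °C → rt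
Reagents that add atoms: acetic anhydride, CC(=O)OC(C)=O
Why: Standard O-acetylation of the catechol puts one protecting-group type on all phenolic oxygens and lowers the electron density of ring C, which should shield the C2–O1 benzylic ether from ionisation and the catechol from oxidation in the palladium step.

Step 5
Reactants: 12 3,5-dihydroxybenzaldehyde
Product: 14 3,5-diacetoxystyrene, via dipotassium 5-ethenylbenzene-1,3-diolate 13 (not isolated)
Conditions: Ph3PCH3Br (1.3 equiv), KOtBu (3.4 equiv), THF, 0 °C → rt; then Ac2O, 0 °C → rt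
Reagents that add atoms: methyltriphenylphosphonium bromide, C[P+](c1ccccc1)(c1ccccc1)c1ccccc1.[Br-]; acetic anhydride, CC(=O)OC(C)=O
Why: Wittig methylenation with excess base tolerates the two meta phenoxides, and O-acetylation in the same flask traps the polymerisation-prone dihydroxystyrene as its stable diacetate.

Step 6
Reactants: 11 (2S,3S)-2-(3,4-diacetoxyphenyl)-3-(3,5-diacetoxyphenyl)-2,3-dihydro-1-benzofuran-5-yl trifluoromethanesulfonate; 14 3,5-diacetoxystyrene
Product: 15 5-[(E)-2-[(2S,3S)-2-(3,4-diacetoxyphenyl)-3-(3,5-diacetoxyphenyl)-2,3-dihydro-1-benzofuran-5-yl]ethenyl]-1,3-phenylene diacetate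
Conditions: Pd(OAc)2 (5 mol %), PPh3 (12 mol %), LiCl, Et3N, DMF, 90 °C
Reagents that add atoms: none
Why: Mizoroki–Heck reaction, in which oxidative addition of the aryl triflate to zerovalent palladium, chloride-assisted neutral-pathway syn insertion at the terminal styrene carbon and syn β-hydride elimination should give the (E)-stilbene, while the acetates and the two stereocentres stay unchanged.

Step 7
Reactants: 15 5-[(E)-2-[(2S,3S)-2-(3,4-diacetoxyphenyl)-3-(3,5-diacetoxyphenyl)-2,3-dihydro-1-benzofuran-5-yl]ethenyl]-1,3-phenylene diacetate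
Product: 16 4-[(2S,3S)-3-(3,5-dihydroxyphenyl)-5-[(E)-2-(3,5-dihydroxyphenyl)ethenyl]-2,3-dihydro-1-benzofuran-2-yl]benzene-1,2-diol
Conditions: K2CO3 (cat.), degassed MeOH/THF, 0 °C, argon; then AcOH
Reagents that add atoms: none
Why: Carbonate-catalysed transesterification (methanolysis) of the six aryl acetates at low temperature without oxygen should free the phenols without touching C3, and C2 is already in the thermodynamically preferred trans arrangement.

**Compound list**

1 | piceatannol, (E)-4-[2-(3,5-dihydroxyphenyl)ethenyl]benzene-1,2-diol | Oc1ccc(/C=C/c2cc(O)cc(O)c2)cc1O | starting material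
2 | piceatannol catechol phenylboronate, (E)-5-[2-(2-phenyl-1,3,2-benzodioxaborol-5-yl)ethenyl]benzene-1,3-diol | Oc1cc(O)cc(/C=C/c2ccc3OB(c4ccccc4)Oc3c2)c1 | intermediate
3 | diacetyl piceatannol phenylboronate, (E)-5-[2-(2-phenyl-1,3,2-benzodioxaborol-5-yl)ethenyl]-1,3-phenylene diacetate | CC(=O)Oc1cc(OC(C)=O)cc(/C=C/c2ccc3OB(c4ccccc4)Oc3c2)c1 | intermediate
4 | 3,5-di-O-acetylpiceatannol, (E)-5-[2-(3,4-dihydroxyphenyl)ethenyl]-1,3-phenylene diacetate | CC(=O)Oc1cc(OC(C)=O)cc(/C=C/c2ccc(O)c(O)c2)c1 | intermediate
5 | 1,4-benzoquinone | O=C1C=CC(=O)C=C1 | starting material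
6 | quinone methide hydroquinone, 5-[(1S)-1-(2,5-dihydroxyphenyl)-2-(3-hydroxy-4-oxocyclohexa-2,5-dien-1-ylidene)ethyl]-1,3-phenylene diacetate (methide geometry not defined) | Oc1ccc(O)c(c1)[C@H](c1cc(OC(C)=O)cc(OC(C)=O)c1)C=C1C=CC(=O)C(O)=C1 | intermediate
7 | 5-[(2S,3S)-2-(3,4-dihydroxyphenyl)-5-hydroxy-2,3-dihydro-1-benzofuran-3-yl]-1,3-phenylene diacetate | Oc1ccc2c(c1)[C@H](c1cc(OC(C)=O)cc(OC(C)=O)c1)[C@@H](c1ccc(O)c(O)c1)O2 | intermediate
8 | triol catechol phenylboronate, 5-[(2S,3S)-5-hydroxy-2-(2-phenyl-1,3,2-benzodioxaborol-5-yl)-2,3-dihydro-1-benzofuran-3-yl]-1,3-phenylene diacetate | Oc1ccc2c(c1)[C@H](c1cc(OC(C)=O)cc(OC(C)=O)c1)[C@@H](c1ccc3OB(c4ccccc4)Oc3c1)O2 | intermediate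
9 | triflate phenylboronate, (2S,3S)-3-(3,5-diacetoxyphenyl)-2-(2-phenyl-1,3,2-benzodioxaborol-5-yl)-2,3-dihydro-1-benzofuran-5-yl trifluoromethanesulfonate | O=S(=O)(Oc1ccc2c(c1)[C@H](c1cc(OC(C)=O)cc(OC(C)=O)c1)[C@@H](c1ccc3OB(c4ccccc4)Oc3c1)O2)C(F)(F)F | intermediate
10 | (2S,3S)-3-(3,5-diacetoxyphenyl)-2-(3,4-dihydroxyphenyl)-2,3-dihydro-1-benzofuran-5-yl trifluoromethanesulfonate | O=S(=O)(Oc1ccc2c(c1)[C@H](c1cc(OC(C)=O)cc(OC(C)=O)c1)[C@@H](c1ccc(O)c(O)c1)O2)C(F)(F)F | intermediate
11 | (2S,3S)-2-(3,4-diacetoxyphenyl)-3-(3,5-diacetoxyphenyl)-2,3-dihydro-1-benzofuran-5-yl trifluoromethanesulfonate | O=S(=O)(Oc1ccc2c(c1)[C@H](c1cc(OC(C)=O)cc(OC(C)=O)c1)[C@@H](c1ccc(OC(C)=O)c(OC(C)=O)c1)O2)C(F)(F)F | intermediate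
12 | 3,5-dihydroxybenzaldehyde | O=Cc1cc(O)cc(O)c1 | starting material
13 | dipotassium 5-ethenylbenzene-1,3-diolate (3,5-dihydroxystyrene as its bis-phenoxide) | C=Cc1cc([O-])cc([O-])c1.[K+].[K+] | intermediate
14 | 3,5-diacetoxystyrene, 5-ethenyl-1,3-phenylene diacetate | C=Cc1cc(OC(C)=O)cc(OC(C)=O)c1 | intermediate
15 | target hexaacetate, 5-[(E)-2-[(2S,3S)-2-(3,4-diacetoxyphenyl)-3-(3,5-diacetoxyphenyl)-2,3-dihydro-1-benzofuran-5-yl]ethenyl]-1,3-phenylene diacetate | CC(=O)Oc1cc(OC(C)=O)cc(/C=C/c2ccc3c(c2)[C@H](c2cc(OC(C)=O)cc(OC(C)=O)c2)[C@@H](c2ccc(OC(C)=O)c(OC(C)=O)c2)O3)c1 | intermediate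
16 | 4-[(2S,3S)-3-(3,5-dihydroxyphenyl)-5-[(E)-2-(3,5-dihydroxyphenyl)ethenyl]-2,3-dihydro-1-benzofuran-2-yl]benzene-1,2-diol | Oc1cc(O)cc(/C=C/c2ccc3c(c2)[C@H](c2cc(O)cc(O)c2)[C@@H](c2ccc(O)c(O)c2)O3)c1 | target

**Step count and risks**

Total steps: 7. Longest linear sequence: 6 (steps 1, 2, 3, 4, 6 and 7, from 1).

Steps most likely to fail:

Step 2 (Proposed new method). The hydrogen-bonded transition state may discriminate the two olefin faces poorly, or hydrogen and electron transfer between the free catechol and the quinone may outrun the C–C bond formation. The fallback uses known chemistry and sets out from 4. Both catechol hydroxyls are silylated (TBSCl, imidazole, DMF) to give (E)-5-[2-[3,4-bis(tert-butyldimethylsilyloxy)phenyl]ethenyl]-1,3-phenylene diacetate F1. F1 and 5 are then joined in the Lewis-acid-promoted quinone–styrene [3+2] annulation (TiCl4–Ti(OiPr)4, CH2Cl2, −78 °C), in which the C4' silyloxy group stabilises the benzylic cation that the ring A oxygen captures. This should give the trans adduct as a racemate, that is the (2S,3S)-bis-silyl ether F2 together with its (2R,3R)-enantiomer F3. The two are separated by preparative chromatography on a polysaccharide carbamate chiral stationary phase. Desilylation of F2 with HF·pyridine in THF, which leaves the acetates alone, comes back to the route at 7.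

Step 3. The boronate mask may slip under the amine base (exchange of boron off the catechol), so that sulfonylation also occurs on ring C. The fallback sets out from 7 and replaces the transient mask by an isolable one. 1,1'-Carbonyldiimidazole in THF should convert the catechol into the cyclic carbonate F4; a carbonyl that lands on the C5 oxygen is passed on to a free catechol or hydrolysed on work-up. Triflation (PhNTf2, Et3N, CH2Cl2) gives the carbonate triflate F5. The Heck reaction with 14 under the conditions of step 6 gives the carbonate tetraacetate stilbene F6. Methanolysis with K2CO3 in MeOH under argon removes the carbonate together with the four acetates and comes back to the route at 16.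

Step 6. Insertion with the opposite regiochemistry (branched diarylethene) and base-induced loss of acetyl groups at 90 °C may erode the coupling. The fallback sets out from 11 and forms the stilbene double bond by metathesis instead of insertion. Stille coupling with tributyl(vinyl)stannane (Pd(PPh3)4, LiCl, dioxane, 90 °C) should give the 5-vinyl tetraacetate F7. Olefin cross-metathesis of F7 with an excess of 14 (second-generation Grubbs catalyst, CH2Cl2, 40 °C) should give the E-stilbene and comes back to the route at 15.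

**Further compounds**

F1 | step 2 | (E)-5-[2-[3,4-bis(tert-butyldimethylsilyloxy)phenyl]ethenyl]-1,3-phenylene diacetate | CC(=O)Oc1cc(OC(C)=O)cc(/C=C/c2ccc(O[Si](C)(C)C(C)(C)C)c(O[Si](C)(C)C(C)(C)C)c2)c1
F2 | step 2 | 5-[(2S,3S)-2-[3,4-bis(tert-butyldimethylsilyloxy)phenyl]-5-hydroxy-2,3-dihydro-1-benzofuran-3-yl]-1,3-phenylene diacetate | Oc1ccc2c(c1)[C@H](c1cc(OC(C)=O)cc(OC(C)=O)c1)[C@@H](c1ccc(O[Si](C)(C)C(C)(C)C)c(O[Si](C)(C)C(C)(C)C)c1)O2
F3 | step 2 | 5-[(2R,3R)-2-[3,4-bis(tert-butyldimethylsilyloxy)phenyl]-5-hydroxy-2,3-dihydro-1-benzofuran-3-yl]-1,3-phenylene diacetate | Oc1ccc2c(c1)[C@@H](c1cc(OC(C)=O)cc(OC(C)=O)c1)[C@H](c1ccc(O[Si](C)(C)C(C)(C)C)c(O[Si](C)(C)C(C)(C)C)c1)O2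
F4 | step 3 | 5-[(2S,3S)-5-hydroxy-2-(2-oxo-1,3-benzodioxol-5-yl)-2,3-dihydro-1-benzofuran-3-yl]-1,3-phenylene diacetate | Oc1ccc2c(c1)[C@H](c1cc(OC(C)=O)cc(OC(C)=O)c1)[C@@H](c1ccc3OC(=O)Oc3c1)O2
F5 | step 3 | (2S,3S)-3-(3,5-diacetoxyphenyl)-2-(2-oxo-1,3-benzodioxol-5-yl)-2,3-dihydro-1-benzofuran-5-yl trifluoromethanesulfonate | O=S(=O)(Oc1ccc2c(c1)[C@H](c1cc(OC(C)=O)cc(OC(C)=O)c1)[C@@H](c1ccc3OC(=O)Oc3c1)O2)C(F)(F)F
F6 | step 3 | 5-[(E)-2-[(2S,3S)-3-(3,5-diacetoxyphenyl)-2-(2-oxo-1,3-benzodioxol-5-yl)-2,3-dihydro-1-benzofuran-5-yl]ethenyl]-1,3-phenylene diacetate | CC(=O)Oc1cc(OC(C)=O)cc(/C=C/c2ccc3c(c2)[C@H](c2cc(OC(C)=O)cc(OC(C)=O)c2)[C@@H](c2ccc4OC(=O)Oc4c2)O3)c1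
F7 | step 6 | 4-[(2S,3S)-3-(3,5-diacetoxyphenyl)-5-ethenyl-2,3-dihydro-1-benzofuran-2-yl]-1,2-phenylene diacetate | C=Cc1ccc2c(c1)[C@H](c1cc(OC(C)=O)cc(OC(C)=O)c1)[C@@H](c1ccc(OC(C)=O)c(OC(C)=O)c1)O2
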